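**Retrosynthetic overview**
1. Numbering follows the germacrane skeleton (ring C-1 to C-10, methyls C-14/C-15, lactone carbons C-11 to C-13). The ten-membered ring is closed last, by ring-closing metathesis at C2=C3; before that the C-8 ester is made (Yamaguchi) from (2S,3R)-2,3-dimethyloxirane-2-carboxylic acid, itself from tiglyl alcohol by Sharpless epoxidation and oxidation.
2. Key disconnection: the O–C6 and C11–C7 bonds of the α-methylene-γ-butyrolactone, back to 2-bromoacrylic acid and an acyclic (4Z,6E)-diene carrying the C-8 silyl ether. Forward, a palladium-catalysed Larock-type [3+2] heteroannulation builds the lactone ring first, then the carbocycle; both oxiranes come from Sharpless epoxidations of primary allylic alcohols.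
3. Feature that makes the key step possible: C-6 of the lactone is allylic to the ring alkene C4=C5 and C-7 is its neighbour, so the C6–C7 edge of the five-membered ring is the footprint of the terminal alkene of a C4=C5–C6=C7 diene. Carbon adds at C-7, a π-allyl spans C-4 to C-6, and the carboxylate closes the five-membered ring at C-6 while C4=C5 survives as the Z alkene.
4. The diene is assembled by an asymmetric vinylogous Mukaiyama aldol (C8–C9 bond, C-8 stereocentre) between (2E,4Z)-5,7-dimethylocta-2,4,6-trienal and the silyl dienolate of methyl 3-methylbut-2-enoate, then ester reduction and Sharpless epoxidation (C-1, C-10).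
5. The 2-methylprop-1-enyl cap on C-3 works twice: it blocks the far diene terminus in the annulation and leaves as 2-methylpropene in the metathesis.

Key step: step 12

Assumption: in step 8 the (R,R)-bisphosphoramide is taken to direct the dienolate to the Re face of the enal (giving 5R); if its sense is the opposite, the (S,S)-catalyst is used.

Step 1
Reactants: 1 (E)-2-methylbut-2-en-1-ol
Product: 2 [(2R,3R)-2,3-dimethyloxiran-2-yl]methanol
Conditions: Ti(OiPr)4 (10 mol %), D-(−)-diethyl tartrate (12 mol %), t-BuOOH, 4 Å MS, CH2Cl2, −20 °C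
Reagents that add atoms: tert-butyl hydroperoxide, CC(C)(C)OO
Why: Sharpless asymmetric epoxidation of a primary E-allylic alcohol; D-(−)-tartrate should deliver oxygen to the face that gives the (2R,3R)-epoxy alcohol (mirror of the (2S,3S) series obtained with L-(+)-tartrate), and the E geometry fixes the two methyl groups cis.

Step 2
Reactants: 2 [(2R,3R)-2,3-dimethyloxiran-2-yl]methanol
Product: 4 (2S,3R)-2,3-dimethyloxirane-2-carboxylic acid, via epoxy aldehyde 3 (not isolated)
Conditions: TEMPO (10 mol %), PhI(OAc)2 (2.2 equiv), MeCN/H2O 1:1, rt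
Reagents that add atoms: water, O
Why: Oxoammonium oxidation of the primary alcohol to the aldehyde and of its hydrate to the acid under near-neutral conditions should leave the oxirane and both stereocentres untouched (the descriptor at C-2 changes only through priorities).

Step 3
Reactants: 5 but-2-yn-1-ol
Product: 7 (Z)-3-iodobut-2-en-1-ol, via cyclic sodium alkenylalanate 6 (not isolated)
Conditions: NaAlH2(OCH2CH2OMe)2 (Red-Al), THF, 0 °C to rt; then I2, −78 °C to 0 °C
Reagents that add atoms: iodine, II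
Why: Alkoxide-directed trans-hydroalumination places aluminium on C-3 syn to the CH2O group and iodinolysis with retention should give the Z iodide, which fixes the later C4=C5 geometry.

Step 4
Reactants: 7 (Z)-3-iodobut-2-en-1-ol
Product: 8 (Z)-3-iodobut-2-enal
Conditions: MnO2 (excess), CH2Cl2, rt, dark
Reagents that add atoms: none
Why: Heterogeneous allylic oxidation with MnO2 is neutral and should not isomerise the Z alkene or touch the vinyl iodide.

Step 5
Reactants: 8 (Z)-3-iodobut-2-enal
Product: 9 (2E,4Z)-5-iodohexa-2,4-dienal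
Conditions: Ph3P=CHCHO (1.05 equiv), CH2Cl2, rt to 40 °C
Reagents that add atoms: (triphenylphosphoranylidene)acetaldehyde, O=CC=P(c1ccccc1)(c1ccccc1)c1ccccc1
Why: Wittig reaction with a stabilised ylide should give the E enal (future C6=C7) and one equivalent of ylide limits a second homologation.

Step 6
Reactants: 9 (2E,4Z)-5-iodohexa-2,4-dienal; 10 4,4,5,5-tetramethyl-2-(2-methylprop-1-en-1-yl)-1,3,2-dioxaborolane
Product: 11 (2E,4Z)-5,7-dimethylocta-2,4,6-trienal
Conditions: Pd(PPh3)4 (5 mol %), aq. K3PO4 (2 equiv), THF, 40 °C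
Reagents that add atoms: none
Why: Suzuki–Miyaura coupling proceeds with retention at both alkenes and installs the 2-methylprop-1-enyl cap; coupling after the chain extension avoids a (Z)-dienal that could close to a 2H-pyran.

Step 7
Reactants: 12 methyl 3-methylbut-2-enoate
Product: 14 tert-butyl[(1-methoxy-3-methylbuta-1,3-dien-1-yl)oxy]dimethylsilane, via lithium dienolate 13 (not isolated)
Conditions: LiN(iPr)2, THF/DMPU, −78 °C; then t-BuMe2SiCl, −78 °C to rt
Reagents that add atoms: tert-butyldimethylsilyl chloride, C[Si](C)(Cl)C(C)(C)C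
Why: Kinetic γ-deprotonation of the senecioate gives the dienolate, which is silylated on oxygen to the silyl dienol ether (ketene acetal geometry is of no consequence).

Step 8
Reactants: 11 (2E,4Z)-5,7-dimethylocta-2,4,6-trienal; 14 tert-butyl[(1-methoxy-3-methylbuta-1,3-dien-1-yl)oxy]dimethylsilane
Product: 15 methyl (2E,5R,6E,8Z)-5-hydroxy-3,9,11-trimethyldodeca-2,6,8,10-tetraenoate
Conditions: SiCl4 (1.1 equiv), (R,R)-binaphthyldiamine-derived bisphosphoramide (5 mol %), iPr2NEt (10 mol %), CH2Cl2, −78 °C; aq. NaHCO3/KF work-up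
Reagents that add atoms: none
Why: Lewis-base-activated SiCl4 vinylogous Mukaiyama aldol: the dienolate attacks through its γ-CH2 (C8–C9 bond), the s-trans dienolate should give the 2E enoate (future E-C1=C10), and the chiral chlorosilyl cation selects the Re face of the enal to set C-8 (5R).

Step 9
Reactants: 15 methyl (2E,5R,6E,8Z)-5-hydroxy-3,9,11-trimethyldodeca-2,6,8,10-tetraenoate
Product: 16 methyl (2E,5R,6E,8Z)-5-[(tert-butyldimethylsilyl)oxy]-3,9,11-trimethyldodeca-2,6,8,10-tetraenoate
Conditions: t-BuMe2SiCl, imidazole, DMF, 0 °C to rt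
Reagents that add atoms: tert-butyldimethylsilyl chloride, C[Si](C)(Cl)C(C)(C)C
Why: Silylation under non-acidic conditions protects the ionisable trienyl carbinol and provides the bulky group that later steers the annulation.

Step 10
Reactants: 16 methyl (2E,5R,6E,8Z)-5-[(tert-butyldimethylsilyl)oxy]-3,9,11-trimethyldodeca-2,6,8,10-tetraenoate
Product: 17 (2E,5R,6E,8Z)-5-[(tert-butyldimethylsilyl)oxy]-3,9,11-trimethyldodeca-2,6,8,10-tetraen-1-ol
Conditions: iBu2AlH (2.5 equiv), CH2Cl2, −78 °C; Rochelle salt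
Reagents that add atoms: none
Why: 1,2-Reduction of the enoate by iBu2AlH gives the primary allylic alcohol without touching the triene or the silyl ether.

Step 11
Reactants: 17 (2E,5R,6E,8Z)-5-[(tert-butyldimethylsilyl)oxy]-3,9,11-trimethyldodeca-2,6,8,10-tetraen-1-ol
Product: 18 [(2R,3R)-3-{(2R,3E,5Z)-2-[(tert-butyldimethylsilyl)oxy]-6,8-dimethylnona-3,5,7-trien-1-yl}-3-methyloxiran-2-yl]methanol
Conditions: Ti(OiPr)4 (10 mol %), D-(−)-diethyl tartrate (12 mol %), t-BuOOH, 4 Å MS, CH2Cl2, −25 °C
Reagents that add atoms: tert-butyl hydroperoxide, CC(C)(C)OO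
Why: Sharpless asymmetric epoxidation acts only on the one allylic alcohol; D-(−)-tartrate should give the (2R,3R)-epoxy alcohol (C-1 R, C-10 R, trans oxirane from the E alkene) under reagent control.

Step 12
Reactants: 18 [(2R,3R)-3-{(2R,3E,5Z)-2-[(tert-butyldimethylsilyl)oxy]-6,8-dimethylnona-3,5,7-trien-1-yl}-3-methyloxiran-2-yl]methanol; 19 2-bromoprop-2-enoic acid
Product: 20 (4S,5R)-4-{(1R)-1-[(tert-butyldimethylsilyl)oxy]-2-[(2R,3R)-3-(hydroxymethyl)-2-methyloxiran-2-yl]ethyl}-5-[(1Z)-2,4-dimethylpenta-1,3-dien-1-yl]-3-methylideneoxolan-2-one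
Conditions: Pd(OAc)2 (10 mol %), tri(2-furyl)phosphine (20 mol %), K2CO3 (3 equiv), n-Bu4NCl (1 equiv), DMF, 45 °C, dark
Reagents that add atoms: none
Why: Zerovalent palladium inserts into the C–Br bond of the 2-bromoacrylate, the alkenylpalladium adds syn across the only 1,2-disubstituted alkene (C6=C7) with carbon going to C-7, because the other terminus (the dimethyl-substituted cap carbon beyond C-3) cannot accept carbon, and the π-allyl complex spanning C-4 to C-6 is captured at C-6 by the tethered carboxylate. The closest known reaction type is the Larock heteroannulation of 1,3-dienes by vinylic or aryl halides that carry a carboxylic acid. The lactone ring closes by 5-exo attack of the carboxylate oxygen on the allyl terminus C-6, which releases zerovalent palladium. C-7 is controlled by the C-8 stereocentre: in the conformer with H-8 eclipsing the alkene (minimal allylic 1,3-strain) palladium and carbon should add to the face opposite the bulky silyloxy group, which is the 7,8-relationship of the target; C-6 is set trans to C-7 because syn carbopalladation of the E alkene followed by C–O bond formation on the palladium face gives the trans lactone, which is also the thermodynamic isomer if the allylic C–O bond re-ionises. The step needs site selectivity (secured by the substitution pattern), retention of the 4Z geometry (the anti-substituted tertiary allyl terminus C-4 should not become η1-bound before ring closure) and survival of the non-allylic epoxy alcohol, which zerovalent palladium does not ionise. The mild temperature should keep the (Z)-triene from a 1,7-hydrogen shift before it is consumed.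

Step 13
Reactants: 20 (4S,5R)-4-{(1R)-1-[(tert-butyldimethylsilyl)oxy]-2-[(2R,3R)-3-(hydroxymethyl)-2-methyloxiran-2-yl]ethyl}-5-[(1Z)-2,4-dimethylpenta-1,3-dien-1-yl]-3-methylideneoxolan-2-one
Product: 21 (4S,5R)-4-{(1R)-1-[(tert-butyldimethylsilyl)oxy]-2-[(2R,3S)-3-formyl-2-methyloxiran-2-yl]ethyl}-5-[(1Z)-2,4-dimethylpenta-1,3-dien-1-yl]-3-methylideneoxolan-2-one
Conditions: Dess–Martin periodinane (1.3 equiv), NaHCO3, CH2Cl2, 0 °C to rt
Reagents that add atoms: none
Why: Buffered Dess–Martin oxidation converts the primary epoxy alcohol into the epoxy aldehyde and should leave the exo-methylene lactone, the diene and the silyl ether alone (the oxirane descriptor changes only through priorities).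

Step 14
Reactants: 21 (4S,5R)-4-{(1R)-1-[(tert-butyldimethylsilyl)oxy]-2-[(2R,3S)-3-formyl-2-methyloxiran-2-yl]ethyl}-5-[(1Z)-2,4-dimethylpenta-1,3-dien-1-yl]-3-methylideneoxolan-2-one
Product: 22 (4S,5R)-4-{(1R)-1-[(tert-butyldimethylsilyl)oxy]-2-[(2R,3R)-3-ethenyl-2-methyloxiran-2-yl]ethyl}-5-[(1Z)-2,4-dimethylpenta-1,3-dien-1-yl]-3-methylideneoxolan-2-one
Conditions: CH2I2 (5 equiv), Zn (9 equiv), Ti(OiPr)4 (1 equiv), THF, 0 °C to rt
Reagents that add atoms: diiodomethane, ICI
Why: Aldehyde-selective Takai-type methylenation with the gem-dizinc reagent is non-basic, so it should neither add to the α-methylene lactone nor disturb the epoxide stereocentres, and it gives the vinyl epoxide only after the palladium step.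

Step 15
Reactants: 22 (4S,5R)-4-{(1R)-1-[(tert-butyldimethylsilyl)oxy]-2-[(2R,3R)-3-ethenyl-2-methyloxiran-2-yl]ethyl}-5-[(1Z)-2,4-dimethylpenta-1,3-dien-1-yl]-3-methylideneoxolan-2-one
Product: 23 (4R,5R)-4-{(1R)-2-[(2R,3R)-3-ethenyl-2-methyloxiran-2-yl]-1-hydroxyethyl}-5-[(1Z)-2,4-dimethylpenta-1,3-dien-1-yl]-3-methylideneoxolan-2-one
Conditions: Bu4NF (3 equiv), AcOH (3 equiv), THF, 0 °C to rt
Reagents that add atoms: none
Why: Fluoride desilylation buffered with AcOH protonates the C-8 alkoxide at once, so it should not add to C-13 of the methylene lactone or open the vinyl epoxide.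

Step 16
Reactants: 4 (2S,3R)-2,3-dimethyloxirane-2-carboxylic acid; 23 (4R,5R)-4-{(1R)-2-[(2R,3R)-3-ethenyl-2-methyloxiran-2-yl]-1-hydroxyethyl}-5-[(1Z)-2,4-dimethylpenta-1,3-dien-1-yl]-3-methylideneoxolan-2-one
Product: 25 (1R)-2-[(2R,3R)-3-ethenyl-2-methyloxiran-2-yl]-1-[(2R,3R)-2-[(1Z)-2,4-dimethylpenta-1,3-dien-1-yl]-4-methylidene-5-oxooxolan-3-yl]ethyl (2S,3R)-2,3-dimethyloxirane-2-carboxylate, via mixed Yamaguchi anhydride 24 (not isolated)
Conditions: 2,4,6-trichlorobenzoyl chloride, Et3N, toluene, rt; then 23, DMAP, rt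
Reagents that add atoms: none
Why: Yamaguchi esterification acylates the hindered secondary C-8 alcohol through the mixed anhydride with retention at C-8 and without touching either oxirane.

Step 17
Reactants: 25 (1R)-2-[(2R,3R)-3-ethenyl-2-methyloxiran-2-yl]-1-[(2R,3R)-2-[(1Z)-2,4-dimethylpenta-1,3-dien-1-yl]-4-methylidene-5-oxooxolan-3-yl]ethyl (2S,3R)-2,3-dimethyloxirane-2-carboxylate
Product: 26 (1R,6R,7R,8R,10R)-1,10-epoxy-8-{[(2S,3R)-2,3-dimethyloxirane-2-carbonyl]oxy}germacra-2Z,4Z,11(13)-trien-12,6-olide (target)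
Conditions: second-generation Hoveyda–Grubbs catalyst RuCl2(H2IMes)(=CH-C6H4-2-OiPr) (10 mol %), toluene (1 mM), 60 °C, argon sparge
Reagents that add atoms: none
Why: Ring-closing metathesis: the ruthenium alkylidene forms at the terminal vinyl of the vinyl epoxide and closes onto the 2-methylprop-1-enyl alkene with loss of 2-methylpropene; the ring should impose the 2Z geometry, and the exo-methylene cannot take part because either alternative ring would need a trans-fused oxirane on a seven-membered ring or a bridgehead alkene.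

**Compound list**
1 | (E)-2-methylbut-2-en-1-ol | C/C=C(\C)CO | starting material
2 | [(2R,3R)-2,3-dimethyloxiran-2-yl]methanol | OC[C@@]1(C)O[C@@H]1C | intermediate
3 | (2S,3R)-2,3-dimethyloxirane-2-carbaldehyde | O=C[C@@]1(C)O[C@@H]1C | intermediate (not isolated)
4 | (2S,3R)-2,3-dimethyloxirane-2-carboxylic acid | OC(=O)[C@@]1(C)O[C@@H]1C | intermediate
5 | but-2-yn-1-ol | CC#CCO | starting material
6 | cyclic sodium alkenylalanate (sodium 2,2-bis(2-methoxyethoxy)-5-methyl-2,3-dihydro-1,2-oxalumol-2-uide) | [Na+].CC1=CCO[Al-]1(OCCOC)OCCOC | intermediate (not isolated)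
7 | (Z)-3-iodobut-2-en-1-ol | OC/C=C(/C)I | intermediate
8 | (Z)-3-iodobut-2-enal | O=C/C=C(/C)I | intermediate
9 | (2E,4Z)-5-iodohexa-2,4-dienal | O=C/C=C/C=C(/C)I | intermediate
10 | 4,4,5,5-tetramethyl-2-(2-methylprop-1-en-1-yl)-1,3,2-dioxaborolane | CC(C)=CB1OC(C)(C)C(C)(C)O1 | starting material
11 | (2E,4Z)-5,7-dimethylocta-2,4,6-trienal | O=C/C=C/C=C(/C)C=C(C)C | intermediate
12 | methyl 3-methylbut-2-enoate | COC(=O)C=C(C)C | starting material
13 | lithium 1-methoxy-3-methylbuta-1,3-dien-1-olate | [Li+].[O-]C(OC)=CC(C)=C | intermediate (not isolated)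
14 | tert-butyl[(1-methoxy-3-methylbuta-1,3-dien-1-yl)oxy]dimethylsilane (ketene acetal geometry not defined) | C=C(C)C=C(OC)O[Si](C)(C)C(C)(C)C | intermediate
15 | methyl (2E,5R,6E,8Z)-5-hydroxy-3,9,11-trimethyldodeca-2,6,8,10-tetraenoate | COC(=O)/C=C(\C)C[C@@H](O)/C=C/C=C(/C)C=C(C)C | intermediate
16 | methyl (2E,5R,6E,8Z)-5-[(tert-butyldimethylsilyl)oxy]-3,9,11-trimethyldodeca-2,6,8,10-tetraenoate | COC(=O)/C=C(\C)C[C@@H](O[Si](C)(C)C(C)(C)C)/C=C/C=C(/C)C=C(C)C | intermediate
17 | (2E,5R,6E,8Z)-5-[(tert-butyldimethylsilyl)oxy]-3,9,11-trimethyldodeca-2,6,8,10-tetraen-1-ol | OC/C=C(\C)C[C@@H](O[Si](C)(C)C(C)(C)C)/C=C/C=C(/C)C=C(C)C | intermediate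
18 | [(2R,3R)-3-{(2R,3E,5Z)-2-[(tert-butyldimethylsilyl)oxy]-6,8-dimethylnona-3,5,7-trien-1-yl}-3-methyloxiran-2-yl]methanol | OC[C@H]1O[C@]1(C)C[C@@H](O[Si](C)(C)C(C)(C)C)/C=C/C=C(/C)C=C(C)C | intermediate
19 | 2-bromoprop-2-enoic acid (2-bromoacrylic acid) | C=C(Br)C(=O)O | starting material
20 | (4S,5R)-4-{(1R)-1-[(tert-butyldimethylsilyl)oxy]-2-[(2R,3R)-3-(hydroxymethyl)-2-methyloxiran-2-yl]ethyl}-5-[(1Z)-2,4-dimethylpenta-1,3-dien-1-yl]-3-methylideneoxolan-2-one | C=C1C(=O)O[C@H](/C=C(C)\C=C(C)C)[C@H]1[C@H](O[Si](C)(C)C(C)(C)C)C[C@@]2(C)O[C@@H]2CO | intermediate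
21 | (4S,5R)-4-{(1R)-1-[(tert-butyldimethylsilyl)oxy]-2-[(2R,3S)-3-formyl-2-methyloxiran-2-yl]ethyl}-5-[(1Z)-2,4-dimethylpenta-1,3-dien-1-yl]-3-methylideneoxolan-2-one | C=C1C(=O)O[C@H](/C=C(C)\C=C(C)C)[C@H]1[C@H](O[Si](C)(C)C(C)(C)C)C[C@@]2(C)O[C@@H]2C=O | intermediate
22 | (4S,5R)-4-{(1R)-1-[(tert-butyldimethylsilyl)oxy]-2-[(2R,3R)-3-ethenyl-2-methyloxiran-2-yl]ethyl}-5-[(1Z)-2,4-dimethylpenta-1,3-dien-1-yl]-3-methylideneoxolan-2-one | C=C1C(=O)O[C@H](/C=C(C)\C=C(C)C)[C@H]1[C@H](O[Si](C)(C)C(C)(C)C)C[C@@]2(C)O[C@@H]2C=C | intermediate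
23 | (4R,5R)-4-{(1R)-2-[(2R,3R)-3-ethenyl-2-methyloxiran-2-yl]-1-hydroxyethyl}-5-[(1Z)-2,4-dimethylpenta-1,3-dien-1-yl]-3-methylideneoxolan-2-one | C=C1C(=O)O[C@H](/C=C(C)\C=C(C)C)[C@H]1[C@H](O)C[C@@]2(C)O[C@@H]2C=C | intermediate
24 | (2S,3R)-2,3-dimethyloxirane-2-carboxylic 2,4,6-trichlorobenzoic anhydride | O=C(OC(=O)[C@@]1(C)O[C@@H]1C)c2c(Cl)cc(Cl)cc2Cl | intermediate (not isolated)
25 | (1R)-2-[(2R,3R)-3-ethenyl-2-methyloxiran-2-yl]-1-[(2R,3R)-2-[(1Z)-2,4-dimethylpenta-1,3-dien-1-yl]-4-methylidene-5-oxooxolan-3-yl]ethyl (2S,3R)-2,3-dimethyloxirane-2-carboxylate | C=C1C(=O)O[C@H](/C=C(C)\C=C(C)C)[C@H]1[C@H](OC(=O)[C@@]3(C)O[C@@H]3C)C[C@@]2(C)O[C@@H]2C=C | intermediate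
26 | (1R,6R,7R,8R,10R)-1,10-epoxy-8-{[(2S,3R)-2,3-dimethyloxirane-2-carbonyl]oxy}germacra-2Z,4Z,11(13)-trien-12,6-olide | C=C1C(=O)O[C@@H]2/C=C(C)\C=C/[C@H]3O[C@]3(C)C[C@@H](OC(=O)[C@@]3(C)O[C@@H]3C)[C@@H]12 | target

Total steps: 17. Longest linear sequence: 14 steps (steps 3–6 and 8–17, from but-2-yn-1-ol).

**Steps most likely to fail**

Step 12 (annulation). What may go wrong: β-hydride loss from the allylpalladium intermediate before C–O bond formation, carbopalladation on the wrong alkene face, or leakage of the 4Z geometry through π–σ–π isomerisation of the allyl complex. Fallback (radical–polar crossover instead of carbopalladation, run before the epoxide is present): setting out from 17, malonic acid with Mn(OAc)3·2H2O and Cu(OAc)2 in AcOH at rt should add the malonyl radical (made by trivalent manganese) to C-7; divalent copper oxidises the allyl radical and the free carboxyl group closes the lactone at C-6 to give the 11-carboxy lactone allylic alcohol F1. Decarboxylative Mannich methylenation (aqueous formaldehyde, Et2NH, NaOAc/AcOH) should give the α-methylene lactone allylic alcohol F2. Sharpless epoxidation of F2 under the conditions of step 11 comes back to the route at 20.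

Step 17 (ring closure). What may go wrong: oligomerisation outrunning closure of the strained ten-membered ring, catalyst sequestration by the chelating epoxy ester, or closure to the 2E isomer. Fallback (ring closure taken out of the last step and run on a substrate without the side chain): setting out from 22, metathesis of the silyl ether with the same ruthenium catalyst at high dilution should give the macrocyclic silyl ether F3; Bu4NF/AcOH should give the macrocyclic 8-alcohol F4; Yamaguchi acylation of F4 with acid 4 as in step 16 comes back to the route at 26.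

Step 14 (methylenation next to an epoxide and in the presence of the exo-methylene lactone). What may go wrong: Lewis-acid opening of the α,β-epoxy aldehyde or attack of the organozinc reagent on the conjugated methylene. Fallback (the Michael acceptor is stored as a Mannich base so that a plain Wittig reaction can be used): setting out from 20, Me2NH in THF at rt should add to C-13 to give the dimethylamino adduct F5; Dess–Martin oxidation should give the amino epoxy aldehyde F6; Ph3P=CH2 (from Ph3PCH3Br and KN(SiMe3)2, THF, −78 °C) should give the amino vinyl epoxide F7; MeI followed by aqueous NaHCO3, through the methiodide F8 (not isolated), eliminates trimethylamine and comes back to the route at 22.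

Further compounds
F1 | step 12 | (4S,5R)-4-{(1R,3E)-1-[(tert-butyldimethylsilyl)oxy]-5-hydroxy-3-methylpent-3-en-1-yl}-5-[(1Z)-2,4-dimethylpenta-1,3-dien-1-yl]-2-oxooxolane-3-carboxylic acid (C-3 epimers) | OC(=O)C1C(=O)O[C@H](/C=C(C)\C=C(C)C)[C@H]1[C@H](O[Si](C)(C)C(C)(C)C)C/C(C)=C/CO
F2 | step 12 | (4S,5R)-4-{(1R,3E)-1-[(tert-butyldimethylsilyl)oxy]-5-hydroxy-3-methylpent-3-en-1-yl}-5-[(1Z)-2,4-dimethylpenta-1,3-dien-1-yl]-3-methylideneoxolan-2-one | C=C1C(=O)O[C@H](/C=C(C)\C=C(C)C)[C@H]1[C@H](O[Si](C)(C)C(C)(C)C)C/C(C)=C/CO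
F3 | step 17 | (1R,6R,7S,8R,10R)-8-[(tert-butyldimethylsilyl)oxy]-1,10-epoxygermacra-2Z,4Z,11(13)-trien-12,6-olide | C=C1C(=O)O[C@@H]2/C=C(C)\C=C/[C@H]3O[C@]3(C)C[C@@H](O[Si](C)(C)C(C)(C)C)[C@@H]12
F4 | step 17 | (1R,6R,7R,8R,10R)-1,10-epoxy-8-hydroxygermacra-2Z,4Z,11(13)-trien-12,6-olide | C=C1C(=O)O[C@@H]2/C=C(C)\C=C/[C@H]3O[C@]3(C)C[C@@H](O)[C@@H]12
F5 | step 14 | (4S,5R)-4-{(1R)-1-[(tert-butyldimethylsilyl)oxy]-2-[(2R,3R)-3-(hydroxymethyl)-2-methyloxiran-2-yl]ethyl}-3-[(dimethylamino)methyl]-5-[(1Z)-2,4-dimethylpenta-1,3-dien-1-yl]oxolan-2-one (C-3 epimers) | CN(C)CC1C(=O)O[C@H](/C=C(C)\C=C(C)C)[C@H]1[C@H](O[Si](C)(C)C(C)(C)C)C[C@@]2(C)O[C@@H]2CO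
F6 | step 14 | (4S,5R)-4-{(1R)-1-[(tert-butyldimethylsilyl)oxy]-2-[(2R,3S)-3-formyl-2-methyloxiran-2-yl]ethyl}-3-[(dimethylamino)methyl]-5-[(1Z)-2,4-dimethylpenta-1,3-dien-1-yl]oxolan-2-one (C-3 epimers) | CN(C)CC1C(=O)O[C@H](/C=C(C)\C=C(C)C)[C@H]1[C@H](O[Si](C)(C)C(C)(C)C)C[C@@]2(C)O[C@@H]2C=O
F7 | step 14 | (4S,5R)-4-{(1R)-1-[(tert-butyldimethylsilyl)oxy]-2-[(2R,3R)-3-ethenyl-2-methyloxiran-2-yl]ethyl}-3-[(dimethylamino)methyl]-5-[(1Z)-2,4-dimethylpenta-1,3-dien-1-yl]oxolan-2-one (C-3 epimers) | CN(C)CC1C(=O)O[C@H](/C=C(C)\C=C(C)C)[C@H]1[C@H](O[Si](C)(C)C(C)(C)C)C[C@@]2(C)O[C@@H]2C=C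
F8 | step 14 | {(4S,5R)-4-{(1R)-1-[(tert-butyldimethylsilyl)oxy]-2-[(2R,3R)-3-ethenyl-2-methyloxiran-2-yl]ethyl}-5-[(1Z)-2,4-dimethylpenta-1,3-dien-1-yl]-2-oxooxolan-3-yl}-N,N,N-trimethylmethanaminium iodide (C-3 epimers) | C[N+](C)(C)CC1C(=O)O[C@H](/C=C(C)\C=C(C)C)[C@H]1[C@H](O[Si](C)(C)C(C)(C)C)C[C@@]2(C)O[C@@H]2C=C.[I-]
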